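Which set-up keeps the highest share of target among target, isomer of the product and trapped intermediate?

    open intermediate → decomposed reagent (k1 = 0.26 s⁻¹)
    open intermediate ⇌ target (K2 = 1.8, k2 = 0.093 s⁻¹)
    open intermediate ⇌ isomer of the product (K3 = 7.2, k3 = 0.051 s⁻¹)
    substrate + partner → open intermediate + by-product (k4 = 0.25 M⁻¹ s⁻¹)
    open intermediate + capture agent → trapped intermediate (k5 = 0.14 M⁻¹ s⁻¹)

| setting | south | south-east | east | north-west |
|---|---|---|---|---|
| substrate | 0.20 M | 0.20 M | 0.20 M (fed, over 1.50 min) | 0.20 M |
| partner | 0.220 M | 0.220 M | 0.220 M | 0.220 M |
| capture agent | 0.0100 M | 0.0100 M | 0.0100 M | 0.0100 M |
| remark | a single well-mixed tank run continuously and read at steady state, 3.0 min in it on average | one stirred flow tank at steady state, fed with the mixture as stated, mean residence time 9.00 min | a stirred flask in which substrate is dosed at a steady rate over 1.50 min without added volume, worked up at 3.0 min | everything together in a closed stirred flask, run for 3.0 min |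
| time |  |  | 3.0 min | 3.0 min |

- the stated concentrations are those of everything mixed, before any reaction; amounts are the same in each set-up
- the feed brings no volume worth counting
- run time (east): 3.0 min

* the set-up with the highest share of target in all that became target or isomer of the product or trapped intermediate, at the outlet or at the end ("none" if the first two lie within 2 percentage points) (south / south-east / east / north-west / none)
* share of target in all that became target or isomer of the product or trapped intermediate, at the outlet or at the end, south
* share of target in all that became target or isomer of the product or trapped intermediate, at the outlet or at the end, south-east
* share of target in all that became target or isomer of the product or trapped intermediate, at the outlet or at the end, east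
* share of target in all that became target or isomer of the product or trapped intermediate, at the outlet or at the end, north-west

I keep a ledger for substrate, the limiting reagent, at 0.20 M against 0.220 M of partner. Each mole of substrate that reacts becomes a mole of open intermediate. With capture agent as charged, open intermediate leaves at a total first-order constant of

0.405 s⁻¹

so on its first pass each mole of open intermediate splits into these entries:

decomposed reagent 64.1%; target 22.9%; isomer of the product 12.6%; trapped intermediate 0.345%.

Among the counted entries target then holds 64.0%, the share under kinetic control. But two entries stay open: target returns to open intermediate with back constant 0.0517 s⁻¹, and isomer with 0.00708 s⁻¹. Each return is split again, so target drains with a time of 0.419 min and isomer with 2.69 min.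

I measure from the share of target in target plus isomer at equilibrium, the share under thermodynamic control. I call it the resting share, 20.0%.

In a steady tank the level of open intermediate cancels from the ledger, and each entry carries a weight:

weight = forward constant / (1 + back constant × mean time)

Trapped intermediate has no way back, so its weight is 0.00140 s⁻¹. In south the weights are 0.00903 s⁻¹ for target and 0.0224 s⁻¹ for isomer, which gives

south: 27.5%

The same rule at 9.00 min gives

south-east: 21.2%

In north-west, substrate has a half-life of 0.210 min as charged, well inside the run. Fresh supply fades there while target drains faster than isomer, so I expect north-west under 20.0%. East stops dosing at 1.50 min, and the remaining time exceeds the drain time of target, so I expect east under 20.0%. My reckoning gives the flasks a ceiling and no more, and with that ceiling as their score the winner is south.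

The forecast, holding that “the share depends on how recently the target was formed”, names south, with 27.6% for south, 21.3% for south-east, 13.8% for east and 9.1% for north-west.

The simulation gives south as best, with south at 27.6%, south-east at 21.3%, east at 14.4% and north-west at 9.42%, so both flasks stand under the resting share. North-west has not come to rest at 3.0 min: it still holds 5.86% of its charge as substrate and 6.74% as isomer. Ten times the time adds 10.0 isomer drain times. Its share has moved by 5 points at 9.31 min, and at 30.0 min it reads 0.0206%, far under the resting share.

All constants were chosen freely; the result is computed.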